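The earlier runs and the new flask come from a simulation with made-up constants; noise was put on by code.

- In Tuesday's run, between 4.00 h and 6.00 h, J rose by 60.0 % of what X lost. I counted the rest as J lost, and with the mean [X]/[J] of that stretch I read s, the loss constant of J over that of X, as 0.426, a reading with its scatter.

- Tuesday's: X 30 mM; E 0.2 mol%; run made earlier
- flask: X 20 mM; E 0.2 mol%; time 2.5 d
Tuesday's run (percent of the X charged)

| time / h | J / % | X / % |
|---|---|---|
| 0.500 | 7.2 | 93.2 |
| 0.833 | 10.6 | 89.7 |
| 1.33 | 17.8 | 82.6 |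
| 2.00 | 24.2 | 73.1 |
| 4.00 | 40.4 | 55.3 |
| 6.00 | 49.4 | 40.3 |

(each reading ± 1 percentage point)
- when, up to 2.5 d, the flask holds most J
- the amount of J, in percent of the X charged, at that time

- I counted turnovers, N = ln(X charged / X left). Tuesday's run made 0.909 of them by 6.00 h, so its turnover rate, the pseudo-first-order constant of X, was 0.151 h⁻¹.
- For X → J → lost, J peaks at N = ln(s)/(s − 1), which is 1.49.
- My early bound keeps Tuesday's rate: 0.409 d. My late bound lets the loss constants of X and of J fall together in step with [E], so that s stays as read, which is a guess: 0.614 d.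
- Tightening with a square root in [E], and J's loss constant unchanged, I got 0.124 h⁻¹, s = 0.522, N = 1.36, so 0.458 d and 49.2 % J.
- The forecast, 0.56 d (0.42 d to 0.8 d) and 53 % (46 % to 62 %), held that “X → J → lost reproduces the table well”. Its time lay inside my bracket and later than my tightened value, and its J stood higher than mine.

    X + L → G + J (k = 4.20 × 10⁵ L mol⁻¹ s⁻¹)
    E → 2 L (k = 8.10 × 10⁻⁵ min⁻¹)
    X + G → J + G, rate k3*[G]*[X] (k = 4.00 × 10⁵ L mol⁻¹ min⁻¹)
    2 G → Z (k = 2.00 × 10⁶ L mol⁻¹ s⁻¹)
    J ⇌ D (K = 0.960, k = 0.00110 min⁻¹)

- The flask peaked at 0.691 d with 56.0 % J, later than my late bound. X stood at 13.2 % then, which is 2.03 turnovers, more than my 1.49. The flask's mean turnover rate up to then was 0.122 h⁻¹, or 0.808 of the rate read from Tuesday's run, against 0.816, the square root of the ratio of the two [E] charges. Scaled the same way, 0.151 h⁻¹ gives the neighbour flask, with 8.0 mM of X and the same loading of E, 0.916 % X left at 2.5 d; it held 1.2 %.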